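The ten-membered carbocycle is read as a decalin cut at its fusion bond: C1 (ketone) and C6 (lactone carbinol) are both oxygenated and sit 1,6 across the ring. Pb(OAc)4 cleavage of a cis ring-fusion C1/C6 diol therefore unveils, in one operation and without any ring closure, the ten-membered (Z)-4-ene-1,6-dione; the Z C4–C5 alkene is inherited from cyclohexene ring A and C7, C8, C10 pass through untouched. The precursor is a cis-decalin-1,6-diol whose ring B, built from (R)-carvone, carries the C7 2-(silyloxymethyl)vinyl group, C8–OTBS and C10–OTES on one face, and whose ring A comes from two Grignard additions and ring-closing metathesis.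

Key step: step 17

Remarks on the chemistry
- Atom labels: carbocycle C1 (ketone), C2, C3, C4 (ring methyl), C5, C6 (lactone O–CH), C7, C8 (angelate O–CH), C9, C10 (tertiary carbinol); side chain C11 (on C7), C12 (oxygenated carbon), C13 (=CH2). Ring A = C1–C6, ring B = C1, C6, C7–C10. α = the face of ring B that carries the C7 side chain, β = the other face.
- Assumption: the C1 and C6 configurations written for 18–25 are those expected for attack on the β face; both centres are erased in step 17, and any cis ring-fusion diol would serve.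
- Design remark: C8–O stays silylated until the lactone is closed, because a free C8–OH is as well placed as C6–OH to capture C12. The lactonisation uses a nitroxyl/PhI(OAc)2 oxidant because the C6 carbinol is itself allylic.

Step 1
Reactants: 1 (R)-carvone
Product: 2 (5R)-5-(3-hydroxyprop-1-en-2-yl)-2-methylcyclohex-2-en-1-one
Conditions: SeO2 (0.5 equiv), t-BuOOH, CH2Cl2, rt
Reagents that add atoms: tert-butyl hydroperoxide CC(C)(C)OO (oxygen source, relayed by selenium dioxide O=[Se]=O)
Why: Allylic hydroxylation by SeO2 (ene reaction followed by a [2,3]-sigmatropic shift) should select the methyl group of the electron-rich 1,1-disubstituted alkene over the deactivated enone and does not touch the C7 stereocentre.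

Step 2
Reactants: 2 (5R)-5-(3-hydroxyprop-1-en-2-yl)-2-methylcyclohex-2-en-1-one
Product: 3 C12 TBS ether of 2
Conditions: TBSCl, imidazole, DMF, 0 °C to rt
Reagents that add atoms: tert-butyldimethylsilyl chloride CC(C)(C)[Si](C)(C)Cl
Why: Standard silylation of a primary allylic alcohol, chosen because this ether has to survive hydride, organometallic and oxidative steps up to step 19.

Step 3
Reactants: 3 C12 TBS ether of 2
Product: 4 (1R,5R)-allylic alcohol of the cis-carveol type (C1–OH α)
Conditions: NaBH4, CeCl3·7H2O, MeOH, –20 °C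
Reagents that add atoms: none
Why: Luche 1,2-reduction, in which axial hydride delivery to the enone carbonyl (as known for carvone itself) should give the pseudo-equatorial C1 alcohol cis to the C7 side chain.

Step 4
Reactants: 4 (1R,5R)-allylic alcohol
Product: 5 α-epoxy alcohol (C9,C10-epoxide cis to C1–OH)
Conditions: VO(acac)2 (2 mol%), t-BuOOH (decane), CH2Cl2, 0 °C to rt
Reagents that add atoms: tert-butyl hydroperoxide CC(C)(C)OO
Why: Hydroxyl-directed epoxidation of an allylic alcohol by the vanadium alkylperoxide delivers oxygen to the face of the C1 hydroxyl, so the C10–O bond is set α (cis to the C7 side chain) while the undirected C11=C13 alkene is left alone.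

Step 5
Reactants: 5 α-epoxy alcohol
Product: 6 O1 4-methoxybenzyl (PMB) ether of 5
Conditions: NaH, PMBCl, Bu4NI (5 mol%), THF/DMF, 0 °C to rt
Reagents that add atoms: 4-methoxybenzyl chloride COc1ccc(CCl)cc1
Why: Williamson etherification that masks the C1 hydroxyl so that only the C10 oxygen can carry the silicon tether of step 7, the alkoxide being unable to undergo Payne migration because it is cis to the epoxide.

Step 6
Reactants: 6 O1 PMB ether of 5
Product: 9 C10α tertiary allylic alcohol (C8=C9; C1–OPMB), via C9 phenylselenide 7 (not isolated), via C9 selenoxide 8 (not isolated)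
Conditions: (PhSe)2, NaBH4, EtOH, 70 °C; then 30% H2O2, pyridine, THF, 0 °C to rt
Reagents that add atoms: none
Why: Epoxide-to-allylic-alcohol transposition in which phenylselenolate opens the epoxide trans-diaxially at the secondary C9 and the derived selenoxide can only syn-eliminate toward C8 because C10 is quaternary, so the C10 configuration is kept and the alkene lands at C8=C9.

Step 7
Reactants: 9 C10α tertiary allylic alcohol
Product: 11 bridged oxasilolane (O10–SiMe2–C8 on the α face), via O10 dimethylsilyl ether 10 (not isolated)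
Conditions: Me2SiHCl, Et3N, DMAP (5 mol%), CH2Cl2, 0 °C; filter, solvent switch; Pt2[(CH2=CHSiMe2)2O]3 (1 mol%), toluene, 60 °C
Reagents that add atoms: chlorodimethylsilane C[SiH](C)Cl
Why: Tethered intramolecular hydrosilylation of an allylic alcohol, in which the Si–H carried by the α C10 oxygen can reach only C8 (five-membered oxasilolane) and only from the α face, so both the regiochemistry and the C8 configuration are dictated by the tether.

Step 8
Reactants: 11 bridged oxasilolane
Product: 12 C8α,C10α-diol (cis-1,3; C1–OPMB)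
Conditions: 30% H2O2, KF, KHCO3, THF/MeOH, rt to 40 °C
Reagents that add atoms: hydrogen peroxide OO
Why: Tamao oxidation replaces the C8–Si bond by C8–OH with retention, giving the cis-1,3-diol with both oxygens on the face of the C7 side chain.

Step 9
Reactants: 12 C8α,C10α-diol
Product: 14 C8–OTBS C10–OTES PMB ether, via C8 mono-TBS ether 13 (not isolated)
Conditions: TBSOTf (1.1 equiv), 2,6-lutidine, CH2Cl2, –78 °C; then TESOTf (1.5 equiv), –78 to 0 °C
Reagents that add atoms: tert-butyldimethylsilyl triflate CC(C)(C)[Si](C)(C)OS(=O)(=O)C(F)(F)F; triethylsilyl triflate CC[Si](CC)(CC)OS(=O)(=O)C(F)(F)F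
Why: Silyl triflate silylation in order of hindrance, one equivalent of TBSOTf at low temperature taking the secondary C8 hydroxyl and the smaller TESOTf then capping the tertiary C10 hydroxyl, which must be blocked before the key step.

Step 10
Reactants: 14 C8–OTBS C10–OTES PMB ether
Product: 15 C1α alcohol
Conditions: DDQ, CH2Cl2/pH 7 buffer, 0 °C
Reagents that add atoms: none
Why: Oxidative cleavage of the electron-rich benzyl ether by DDQ in buffered wet CH2Cl2 frees O1 without touching silyl ethers or the isolated alkene.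

Step 11
Reactants: 15 C1α alcohol
Product: 16 ring B ketone (C1=O; C8–OTBS; C10–OTES; C12–OTBS)
Conditions: Dess–Martin periodinane, NaHCO3, CH2Cl2, rt
Reagents that add atoms: none
Why: Buffered Dess–Martin oxidation of the only free alcohol gives the ketone, whose C10 neighbour is quaternary and cannot epimerise.

Step 12
Reactants: 16 ring B ketone
Product: 18 C6β-hydroxy ketone, via potassium enolate 17 (not isolated)
Conditions: KHMDS, THF, –78 °C; then 2-(phenylsulfonyl)-3-phenyloxaziridine, –78 °C; aq NH4Cl
Reagents that add atoms: 2-(phenylsulfonyl)-3-phenyloxaziridine O=S(=O)(c1ccccc1)N1OC1c1ccccc1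
Why: Enolate oxidation by a Davis oxaziridine, where only C6 carries alpha hydrogens so the enolate is regiodefined and oxygen should arrive on the β face away from the α substituents (this C6 configuration is erased in step 14).

Step 13
Reactants: 18 C6β-hydroxy ketone; 19 4-bromo-2-methylbut-1-ene
Product: 21 C1-butenyl diol (C1–OH α; C6–OH β), via 3-methylbut-3-enylmagnesium bromide 20 (not isolated)
Conditions: 19, Mg, THF, rt to 40 °C (gives 20, 3 equiv); then 18, LaCl3·2LiCl (1 equiv), THF, –40 to 0 °C
Reagents that add atoms: 4-bromo-2-methylbut-1-ene C=C(C)CCBr (as its Grignard reagent C=C(C)CC[Mg]Br)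
Why: Lanthanum-promoted Grignard 1,2-addition (the additive curbs enolisation and beta-hydride reduction), in which the nucleophile should attack C1 from the β face, anti to the α C10–OTES bond (polar Felkin–Anh) and away from the other α groups, giving the α tertiary alcohol.

Step 14
Reactants: 21 C1-butenyl diol
Product: 22 C6 ketone (C1 tertiary alcohol kept)
Conditions: 2-iodoxybenzoic acid (IBX), DMSO, rt
Reagents that add atoms: none
Why: IBX oxidises the secondary alcohol of a 1,2-diol to the ketone without glycol cleavage and under neutral conditions, so the acidic allylic C7–H is not epimerised.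

Step 15
Reactants: 22 C6 ketone; 23 vinylmagnesium bromide
Product: 24 C1-butenyl C6-vinyl cis-diol (both OH α)
Conditions: 23 (4 equiv), LaCl3·2LiCl (1 equiv), THF, –78 to –20 °C
Reagents that add atoms: vinylmagnesium bromide C=C[Mg]Br
Why: Lanthanum-mediated vinyl Grignard addition to an enolisable ketone, in which attack should again come from the β face (anti to the α C1 oxygen and away from the α C7, C8 and C10 groups), so the new C6 hydroxyl is α and cis to the C1 hydroxyl.

Step 16
Reactants: 24 C1-butenyl C6-vinyl cis-diol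
Product: 25 cis-decalin-1,6-diol (key-step precursor)
Conditions: RuCl2(=CHPh)(PCy3)(H2IMes) (second-generation Grubbs catalyst, 5 mol%), CH2Cl2 (5 mM), 40 °C
Reagents that add atoms: none
Why: Ring-closing metathesis between the vinyl group and the 1,1-disubstituted butenyl alkene closes six-membered ring A (the C11=C13 alkene could only give a four-membered or a tetrasubstituted seven-membered ring), and the endocyclic C4=C5 bond is necessarily cis.

Step 17
Reactants: 25 cis-decalin-1,6-diol
Product: 26 ten-membered (Z)-4-ene-1,6-dione (key-step product)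
Conditions: Pb(OAc)4 (1.1 equiv), K2CO3 (solid), CH2Cl2, –20 to 0 °C; filtration through Celite, solution used at once
Reagents that add atoms: none
Why: Tetravalent lead exchanges two acetates for the cis-disposed C1 and C6 hydroxyls to give a five-membered cyclic lead diester, which collapses in a concerted two-electron fragmentation (lead leaving as Pb(OAc)2) that breaks the shared C1–C6 bond and leaves a carbonyl on each former fusion carbon; this is a Criegee glycol cleavage, the closest known type being Pb(OAc)4 scission of ring-fusion diols of fused bicycles to medium-ring diketones. No ring is closed by bond formation, since the ten-membered carbocycle is simply the periphery of the decalin once its fusion bond is cut, so there is no mode of closure to control. No stereocentre is created: C7, C8 and C10 are spectators and the C4–C5 alkene keeps the Z geometry imposed inside cyclohexene ring A. The selectivity needed is chemoselectivity for the C1/C6 glycol, secured because these are the only free hydroxyls (the C10 oxygen is capped as its TES ether, so the C1–C10 bond cannot enter a lead ester) and because isolated alkenes are inert to the reagent at 0 °C. Solid K2CO3 takes up the acetic acid, so that the product, whose C7–H is both alpha to the C6 ketone and allylic, is not exposed to conditions that would cause transannular aldol closure, C7 epimerisation, alkene migration or loss of the C8 silyloxy group.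

Step 18
Reactants: 26 ten-membered (Z)-4-ene-1,6-dione
Product: 27 (6R)-C6 allylic alcohol
Conditions: NaBH4, CeCl3·7H2O, MeOH/CH2Cl2, –78 °C
Reagents that add atoms: none
Why: Luche reduction, in which the conjugated C6 ketone should be reduced 1,2 in preference to the C1 ketone (shielded by the quaternary C10 bearing OTES) and hydride should add from the ring periphery anti to the C7 side chain (Felkin–Anh) to set the 6R carbinol needed for the trans-fused lactone.

Step 19
Reactants: 27 (6R)-C6 allylic alcohol
Product: 28 C6,C10,C12-triol (C8–OTBS kept)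
Conditions: HF·pyridine, pyridine, THF, 0 °C to rt
Reagents that add atoms: none
Why: Buffered fluoride desilylation graded by accessibility, in which the primary allylic TBS ether and the labile TES ether should go while the secondary TBS ether at C8 (flanked by C7) stays, so that C8–OH cannot compete for C12 in the next step.

Step 20
Reactants: 28 C6,C10,C12-triol
Product: 31 C8–OTBS alpha-methylene lactone, via C12 enal 29 (not isolated), via C6–O–C12 lactol 30 (not isolated)
Conditions: TEMPO (0.2 equiv), PhI(OAc)2 (2.5 equiv), CH2Cl2, rt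
Reagents that add atoms: none
Why: Nitroxyl-catalysed oxidative lactonisation, in which the oxoammonium species oxidises the primary allylic alcohol selectively, the enal is trapped by the C6 hydroxyl as a lactol and this is oxidised on to the lactone without touching the secondary allylic or tertiary carbinols.

Step 21
Reactants: 31 C8–OTBS alpha-methylene lactone
Product: 32 C8,C10-diol lactone
Conditions: HF·pyridine (excess), THF, 0 °C to rt
Reagents that add atoms: none
Why: Fluoride cleavage of the remaining secondary silyl ether under mildly acidic conditions, which avoids the basic media that could add to the alpha-methylene lactone or move the lactone to O8.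

Step 22
Reactants: 32 C8,C10-diol lactone; 33 angelic acid
Product: 35 target 8-O-angelate (CNP0345906.2), via angelic 2,4,6-trichlorobenzoic anhydride 34 (not isolated)
Conditions: 33, 2,4,6-trichlorobenzoyl chloride, Et3N, toluene, rt (gives 34); then 32, toluene, 80 °C
Reagents that add atoms: angelic acid C/C=C(/C)C(=O)O
Why: Yamaguchi-type esterification through the 2,4,6-trichlorobenzoyl mixed anhydride without a nucleophilic catalyst, a protocol that gives angelates without Z-to-E isomerisation, and only the secondary C8 hydroxyl should react because the tertiary C10 hydroxyl is unreactive.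

Compound list
1 | (R)-carvone | CC(=C)[C@@H]1CC=C(C)C(=O)C1 | starting material
2 | (5R)-5-(3-hydroxyprop-1-en-2-yl)-2-methylcyclohex-2-en-1-one (C12 alcohol) | O=C1C[C@H](C(=C)CO)CC=C1C | intermediate
3 | (5R)-5-[3-(tert-butyldimethylsilyloxy)prop-1-en-2-yl]-2-methylcyclohex-2-en-1-one | O=C1C[C@H](C(=C)CO[Si](C)(C)C(C)(C)C)CC=C1C | intermediate
4 | (1R,5R)-allylic alcohol of 3 (cis-carveol type; C1–OH α, cis to the C7 side chain) | O[C@@H]1C[C@H](C(=C)CO[Si](C)(C)C(C)(C)C)CC=C1C | intermediate
5 | α-epoxy alcohol: C9,C10-epoxide, C1–OH and C7 side chain all on the α face | O[C@@H]1C[C@H](C(=C)CO[Si](C)(C)C(C)(C)C)C[C@@H]2O[C@]12C | intermediate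
6 | O1 4-methoxybenzyl ether of 5 | COc1ccc(CO[C@@H]2C[C@H](C(=C)CO[Si](C)(C)C(C)(C)C)C[C@@H]3O[C@]23C)cc1 | intermediate
7 | C9β-phenylselanyl C10α-ol (trans-diaxial opening product of 6) | COc1ccc(CO[C@@H]2C[C@H](C(=C)CO[Si](C)(C)C(C)(C)C)C[C@@H]([Se]c3ccccc3)[C@]2(C)O)cc1 | intermediate
8 | selenoxide of 7 (selenium configuration undefined) | COc1ccc(CO[C@@H]2C[C@H](C(=C)CO[Si](C)(C)C(C)(C)C)C[C@@H]([Se](=O)c3ccccc3)[C@]2(C)O)cc1 | intermediate
9 | tertiary allylic alcohol: C8=C9, C10α-OH (C10 methyl β), C1α-OPMB, C7α side chain | COc1ccc(CO[C@@H]2C[C@H](C(=C)CO[Si](C)(C)C(C)(C)C)C=C[C@]2(C)O)cc1 | intermediate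
10 | O10-dimethylsilyl (Si–H) ether of 9 | COc1ccc(CO[C@@H]2C[C@H](C(=C)CO[Si](C)(C)C(C)(C)C)C=C[C@]2(C)O[SiH](C)C)cc1 | intermediate
11 | bridged oxasilolane: O10–SiMe2–C8, silicon on the α face of C8 | COc1ccc(CO[C@@H]2C[C@H](C(=C)CO[Si](C)(C)C(C)(C)C)[C@H]3C[C@]2(C)O[Si]3(C)C)cc1 | intermediate
12 | C8α,C10α-diol (cis-1,3), C1α-OPMB | COc1ccc(CO[C@@H]2C[C@H](C(=C)CO[Si](C)(C)C(C)(C)C)[C@H](O)C[C@]2(C)O)cc1 | intermediate
13 | C8α-OTBS, C10α-OH, C1α-OPMB | COc1ccc(CO[C@@H]2C[C@H](C(=C)CO[Si](C)(C)C(C)(C)C)[C@H](O[Si](C)(C)C(C)(C)C)C[C@]2(C)O)cc1 | intermediate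
14 | C8α-OTBS, C10α-OTES, C1α-OPMB | COc1ccc(CO[C@@H]2C[C@H](C(=C)CO[Si](C)(C)C(C)(C)C)[C@H](O[Si](C)(C)C(C)(C)C)C[C@]2(C)O[Si](CC)(CC)CC)cc1 | intermediate
15 | C1α-alcohol with C8α-OTBS, C10α-OTES | O[C@@H]1C[C@H](C(=C)CO[Si](C)(C)C(C)(C)C)[C@H](O[Si](C)(C)C(C)(C)C)C[C@]1(C)O[Si](CC)(CC)CC | intermediate
16 | ring B ketone: C1=O, C10α-OTES (methyl β), C8α-OTBS, C7α side chain with C12–OTBS | O=C1C[C@H](C(=C)CO[Si](C)(C)C(C)(C)C)[C@H](O[Si](C)(C)C(C)(C)C)C[C@]1(C)O[Si](CC)(CC)CC | intermediate
17 | potassium enolate of 16 (C1–O, C1=C6) | [K+].[O-]C1=C[C@H](C(=C)CO[Si](C)(C)C(C)(C)C)[C@H](O[Si](C)(C)C(C)(C)C)C[C@]1(C)O[Si](CC)(CC)CC | intermediate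
18 | C6β-hydroxy ketone of 16 | O=C1[C@@H](O)[C@H](C(=C)CO[Si](C)(C)C(C)(C)C)[C@H](O[Si](C)(C)C(C)(C)C)C[C@]1(C)O[Si](CC)(CC)CC | intermediate
19 | 4-bromo-2-methylbut-1-ene | C=C(C)CCBr | starting material
20 | 3-methylbut-3-enylmagnesium bromide | C=C(C)CC[Mg]Br | intermediate
21 | diol: C1 α-OH and β-(3-methylbut-3-enyl); C6 β-OH | O[C@]1(CCC(C)=C)[C@@H](O)[C@H](C(=C)CO[Si](C)(C)C(C)(C)C)[C@H](O[Si](C)(C)C(C)(C)C)C[C@]1(C)O[Si](CC)(CC)CC | intermediate
22 | C6 ketone; C1 α-OH and β-butenyl | O[C@]1(CCC(C)=C)C(=O)[C@H](C(=C)CO[Si](C)(C)C(C)(C)C)[C@H](O[Si](C)(C)C(C)(C)C)C[C@]1(C)O[Si](CC)(CC)CC | intermediate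
23 | vinylmagnesium bromide | C=C[Mg]Br | starting material
24 | cis-1,2-diol: C1 α-OH/β-butenyl, C6 α-OH/β-vinyl | O[C@]1(CCC(C)=C)[C@@](O)(C=C)[C@H](C(=C)CO[Si](C)(C)C(C)(C)C)[C@H](O[Si](C)(C)C(C)(C)C)C[C@]1(C)O[Si](CC)(CC)CC | intermediate
25 | cis-decalin-1,6-diol: ring A cyclohexene (C4 methyl, C4=C5) on the β face; C1–OH, C6–OH, C7 side chain, C8–OTBS and C10–OTES all α | O[C@]12CCC(C)=C[C@@]1(O)[C@H](C(=C)CO[Si](C)(C)C(C)(C)C)[C@H](O[Si](C)(C)C(C)(C)C)C[C@]2(C)O[Si](CC)(CC)CC | intermediate
26 | ten-membered (4Z)-4-ene-1,6-dione; C7, C8, C10 as in the target; C8–OTBS, C10–OTES, C12–OTBS | O=C1/C=C(/C)CCC(=O)[C@@](C)(O[Si](CC)(CC)CC)C[C@@H](O[Si](C)(C)C(C)(C)C)[C@H]1C(=C)CO[Si](C)(C)C(C)(C)C | intermediate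
27 | (6R)-allylic alcohol of 26 (C6 configuration of the target) | O[C@@H]1/C=C(/C)CCC(=O)[C@@](C)(O[Si](CC)(CC)CC)C[C@@H](O[Si](C)(C)C(C)(C)C)[C@H]1C(=C)CO[Si](C)(C)C(C)(C)C | intermediate
28 | C6,C10,C12-triol, C8–OTBS, C1 ketone | O[C@@H]1/C=C(/C)CCC(=O)[C@@](C)(O)C[C@@H](O[Si](C)(C)C(C)(C)C)[C@H]1C(=C)CO | intermediate
29 | C12 enal of 28 | O[C@@H]1/C=C(/C)CCC(=O)[C@@](C)(O)C[C@@H](O[Si](C)(C)C(C)(C)C)[C@H]1C(=C)C=O | intermediate
30 | C6–O–C12 lactol (anomeric mixture) | C=C1C(O)O[C@@H]2/C=C(/C)CCC(=O)[C@@](C)(O)C[C@@H](O[Si](C)(C)C(C)(C)C)[C@@H]12 | intermediate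
31 | trans-fused 6,12-lactone with exo-methylene, C8–OTBS, C10–OH | C=C1C(=O)O[C@@H]2/C=C(/C)CCC(=O)[C@@](C)(O)C[C@@H](O[Si](C)(C)C(C)(C)C)[C@@H]12 | intermediate
32 | 6,12-lactone with free C8–OH and C10–OH | C=C1C(=O)O[C@@H]2/C=C(/C)CCC(=O)[C@@](C)(O)C[C@@H](O)[C@@H]12 | intermediate
33 | angelic acid, (Z)-2-methylbut-2-enoic acid | C/C=C(/C)C(=O)O | starting material
34 | angelic 2,4,6-trichlorobenzoic anhydride | C/C=C(/C)C(=O)OC(=O)c1c(Cl)cc(Cl)cc1Cl | intermediate
35 | CNP0345906.2: (6R,7R,8R,10S,4Z)-8-angeloyloxy-10-hydroxy-1-oxogermacra-4,11(13)-dien-6,12-olide | C=C1C(=O)O[C@@H]2/C=C(/C)CCC(=O)[C@@](C)(O)C[C@@H](OC(=O)/C(C)=C\C)[C@@H]12 | target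

Total step count: 22. Longest linear sequence: 22 steps, from (R)-carvone 1 to 35.

Steps most likely to fail

Step 17 (glycol cleavage). The hindered ditertiary glycol may be slow to form the cyclic lead diester. The enedione may also be lost after it forms, through transannular aldol closure, epimerisation at C7 or migration of the C11=C13 alkene into conjugation during filtration and handling. The fallback changes the approach from isolating the dione to generating it only transiently without lead. It sets out from 25, which is cleaved with PhI(OAc)2 in CH2Cl2 at 0 °C; the cold solution is then diluted with MeOH and treated at –78 °C with CeCl3·7H2O and NaBH4. It comes back to the route at 27 and makes no compound outside the list (F0).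

Step 18 (C6 reduction). Hydride delivery to the flexible ten-membered ring may show poor facial selectivity and favour the wrong C6 face. The fallback sets out from 26 and accepts that outcome: the (6S)-allylic alcohol F1 is inverted by a Mitsunobu reaction (4-nitrobenzoic acid, PPh3, diisopropyl azodicarboxylate, THF, 0 °C) to the (6R)-4-nitrobenzoate F2. Cleavage with K2CO3 in MeOH at 0 °C returns to the route at 27.

Step 7 (tethered hydrosilylation). The Si–H may fail to add across the hindered cis-disubstituted C8=C9 bond, or a platinum hydride may move that alkene toward C7 before cyclisation. The fallback sets out from 9 and builds the C8 oxygen through a ketone instead. Babler–Dauben oxidative transposition with pyridinium chlorochromate (C5H5NH)[CrO3Cl] and NaOAc in CH2Cl2 gives the C8 enone F3 (C9=C10). LiBH(s-Bu)3 at –78 °C reduces it 1,2 from the β face to the C8α allylic alcohol F4. VO(acac)2 with t-BuOOH epoxidises syn to that hydroxyl to give the α C9,C10-epoxy alcohol F5. LiAlH4 in THF opens the epoxide at the secondary C9 and comes back to the route at diol 12.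

Further compounds
F0 | step 17 | none | none
F1 | step 18 | (6S)-allylic alcohol, C6 epimer of 27 | O[C@H]1/C=C(/C)CCC(=O)[C@@](C)(O[Si](CC)(CC)CC)C[C@@H](O[Si](C)(C)C(C)(C)C)[C@H]1C(=C)CO[Si](C)(C)C(C)(C)C
F2 | step 18 | (6R)-4-nitrobenzoate of 27 | O=C(O[C@@H]1/C=C(/C)CCC(=O)[C@@](C)(O[Si](CC)(CC)CC)C[C@@H](O[Si](C)(C)C(C)(C)C)[C@H]1C(=C)CO[Si](C)(C)C(C)(C)C)c1ccc(cc1)[N+](=O)[O-]
F3 | step 7 | C8 enone (C9=C10), C1α-OPMB | COc1ccc(CO[C@@H]2C[C@H](C(=C)CO[Si](C)(C)C(C)(C)C)C(=O)C=C2C)cc1
F4 | step 7 | C8α allylic alcohol (C9=C10), C1α-OPMB | COc1ccc(CO[C@@H]2C[C@H](C(=C)CO[Si](C)(C)C(C)(C)C)[C@H](O)C=C2C)cc1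
F5 | step 7 | α C9,C10-epoxide of F4 | COc1ccc(CO[C@@H]2C[C@H](C(=C)CO[Si](C)(C)C(C)(C)C)[C@H](O)[C@@H]3O[C@]23C)cc1
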